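**Strategy.** Ring B (C5–C10) is disconnected at C5–C6 and C9–C10: a Lewis acid-promoted Diels–Alder reaction between the diene C6=C7–C8(CH3)=C9, which carries a butynyl chain, and the C5=C10 double bond of an (S)-configured α,β-unsaturated δ-lactone. The lactone is a temporary ring that ties C19–O to C20 at the acid level, exploiting the syn-diaxial C19/C20 pair on ring A. It locks the dienophile Z and acts as the endo director. One operation closes ring B and sets C5, C9 and C10. Ring A is closed afterwards by enolate alkylation at C10, C20 is reduced to methyl, and the C7=C8 alkene becomes the C8 carbinol.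

Key step: step 5

Remark: atoms carry labdane numbers throughout, also before ring A exists (C1–C10 decalin, C11–C16 side chain, C17 on C8, C18/C19 on C4, C20 on C10); β is the face of the C10 methyl group.
Assumption: the (S)-configured prolinol catalyst is taken to give the (R)-aldehyde 2, by analogy with other enamine α-functionalisations by this catalyst; if the sense were opposite, its enantiomer would be used.
Assumption: 5-chloropentanal and pent-4-ynal are purchased.

**Step 1**
Reactants: 1 5-chloropentanal
Product: 2 (R)-5-chloro-2-(hydroxymethyl)pentanal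
Conditions: 37% aq. CH2O, (S)-α,α-diphenylprolinol trimethylsilyl ether (10 mol%), toluene, NaH2PO4/Na2HPO4 buffer (pH 7), 23 °C; used crude
Reagents that add atoms: formaldehyde, C=O
Why: Enamine-catalysed cross-aldol reaction (α-hydroxymethylation) of a linear aldehyde, in which the E-enamine should be attacked on the face remote from the CPh2(OSiMe3) group, which sets C4 as R.

**Step 2**
Reactants: 2 (R)-5-chloro-2-(hydroxymethyl)pentanal
Product: 4 (S)-5-(3-chloropropyl)-5,6-dihydro-2H-pyran-2-one, via Z-hydroxy enoate 3 (not isolated)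
Conditions: (CF3CH2O)2P(O)CH2CO2Me, KN(SiMe3)2, 18-crown-6, THF, −78 °C; then TsOH·H2O (cat.), CH2Cl2, 23 °C
Reagents that add atoms: methyl bis(2,2,2-trifluoroethyl)phosphonoacetate, COC(=O)CP(=O)(OCC(F)(F)F)OCC(F)(F)F
Why: The Still–Gennari variant of the Horner–Wadsworth–Emmons olefination should give the Z-enoate at −78 °C without touching C4, and only the Z-δ-hydroxy ester can lactonise to the six-membered ring.

**Step 3**
Reactants: 5 pent-4-ynal
Product: 6 (E)-2-methylhept-2-en-6-ynal
Conditions: Ph3P=C(CH3)CHO, toluene, 90 °C
Reagents that add atoms: 2-(triphenylphosphoranylidene)propanal, CC(C=O)=P(c1ccccc1)(c1ccccc1)c1ccccc1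
Why: Wittig olefination with a stabilised formyl ylide is E-selective for the trisubstituted enal, which fixes the C8=C9 geometry of the later diene.

**Step 4**
Reactants: 6 (E)-2-methylhept-2-en-6-ynal
Product: 7 (E)-3-methylocta-1,3-dien-7-yne
Conditions: Ph3PCH3Br, KOt-Bu, THF, 0 °C
Reagents that add atoms: methyltriphenylphosphonium bromide, [Br-].C[P+](c1ccccc1)(c1ccccc1)c1ccccc1
Why: Wittig methylenation of the enal carbonyl (1,2-addition) leaves the E-trisubstituted alkene untouched and forms no stereocentre.

**Step 5**
Reactants: 4 (S)-5-(3-chloropropyl)-5,6-dihydro-2H-pyran-2-one; 7 (E)-3-methylocta-1,3-dien-7-yne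
Product: 8 (4S,4aS,8R,8aR)-8-(but-3-yn-1-yl)-4-(3-chloropropyl)-7-methyl-3,4,4a,5,8,8a-hexahydro-1H-isochromen-1-one (cis-fused lactone)
Conditions: EtAlCl2 (1.0 equiv), CH2Cl2, −40 → 0 °C; then 1 M HCl (aq.), 0 °C
Reagents that add atoms: none
Why: Lewis acid-promoted Diels–Alder reaction, closest to known EtAlCl2- or AlCl3-promoted cycloadditions of α,β-unsaturated δ-lactones and 4-substituted cyclohexenones with alkylbutadienes: coordination of EtAlCl2 to the lactone carbonyl lowers the LUMO, and the concerted, asynchronous [4+2] forms C5–C6 ahead of C9–C10. It closes ring B as a cyclohexene by intermolecular [4+2] cycloaddition, suprafacial on both partners, so the new ring is cis-fused to the lactone. C5 is set by approach of the diene to the lactone face anti to the 3-chloropropyl group on the adjacent C4 stereocentre; C9 and C10 follow from the endo transition state, in which the lactone carbonyl lies under the E-diene and the butynyl group ends cis to C20 and to C4. The regiochemistry needed (unsubstituted terminus C6 to the β-carbon C5) is secured by the 1-alkyl substituent of the diene, which raises the coefficient at C6, and by the steric demand at C5; the 2-methyl group opposes this only weakly. Only C5 and C9 must be set correctly here, because C10 passes through its enolate in step 6, and the terminal alkyne and the primary chloride should be spectators toward EtAlCl2 below 0 °C.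

**Step 6**
Reactants: 8 Diels–Alder adduct
Product: 9 15,16,18-trinorlabd-7-en-13-yne-20,19-olide (4α-H, 5α-H, 9α-H; lactone bridge C20(=O)–O–C19 on the β-face)
Conditions: KN(SiMe3)2 (2.2 equiv), THF, −78 → 23 °C; NH4Cl (aq.)
Reagents that add atoms: none
Why: Intramolecular alkylation of the lactone enolate (6-exo-tet) closes ring A, and because the chain on C4 can reach only the α-face of C10, the quaternary centre forms with C1 α and C20 β (trans A/B fusion), so any C10 epimer of 8 converges on 9, while the second equivalent of base holds the terminal alkyne as its acetylide until the quench.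

**Step 7**
Reactants: 9 tricyclic lactone
Product: 10 19,20-epoxy-15,16,18-trinorlabd-7-en-13-yn-20-ol (lactol, both anomers)
Conditions: i-Bu2AlH (1.1 equiv), CH2Cl2, −78 °C; KNaC4H4O6 (aq.)
Reagents that add atoms: none
Why: Partial reduction of a lactone to the lactol with i-Bu2AlH at low temperature is standard, and the new hemiacetal centre at C20 is inconsequential because the next step removes it.

**Step 8**
Reactants: 10 lactol
Product: 12 15,16,18-trinorlabd-7-en-13-yn-19-ol (4α-H), via hydroxy tosylhydrazone 11 (not isolated)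
Conditions: TsNHNH2, MeOH, 65 °C; then NaBH4, 65 °C
Reagents that add atoms: none
Why: The lactol opens to the hydroxy aldehyde, which is trapped as the tosylhydrazone and reduced to the methyl group (Caglioti reduction: hydride addition, loss of sulfinate and N2), conditions that leave alkyne, alkene and all stereocentres untouched.

**Step 9**
Reactants: 12 15,16,18-trinorlabd-7-en-13-yn-19-ol (4α-H)
Product: 13 7α,8α-epoxy-15,16,18-trinorlabd-13-yn-19-ol
Conditions: mCPBA, NaHCO3, CH2Cl2, 0 °C
Reagents that add atoms: 3-chloroperbenzoic acid (mCPBA), O=C(OO)c1cccc(Cl)c1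
Why: Prilezhaev epoxidation of the trisubstituted C7=C8 alkene should occur from the α-face because the axial C10 methyl group shields the β-face, which places the C8 oxygen α and the C8 methyl β; the alkyne is inert to the peracid.

**Step 10**
Reactants: 13 epoxy alcohol
Product: 14 7α,8α-epoxy-15,16,18-trinorlabd-13-yn-19-al
Conditions: Dess–Martin periodinane, NaHCO3, CH2Cl2, 23 °C
Reagents that add atoms: none
Why: Dess–Martin oxidation of the primary C19 alcohol under buffered conditions spares epoxide and alkyne and makes C4–H enolisable for the next step.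

**Step 11**
Reactants: 14 epoxy aldehyde
Product: 15 7α,8α-epoxy-15,16-dinorlabd-13-yn-19-al (4α-methyl, 4β-formyl)
Conditions: KOt-Bu, MeI, THF, −20 → 0 °C
Reagents that add atoms: iodomethane, CI
Why: C-Alkylation of the aldehyde enolate should occur from the equatorial α-face, the axial β-face being blocked by the syn-axial C10 methyl group, which gives the quaternary C4 with the formyl group axial, as is usual for C4 enolates of 10-methyl trans-decalins.

**Step 12**
Reactants: 15 methylated epoxy aldehyde
Product: 16 15,16-dinorlabd-13-yne-8α,19-diol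
Conditions: LiEt3BH (3.5 equiv), THF, 0 → 65 °C
Reagents that add atoms: none
Why: Hydride reduction of the aldehyde and SN2 opening of the trisubstituted epoxide at the secondary carbon C7 leave the oxygen on C8 with its configuration, giving the tertiary 8α-alcohol.

**Step 13**
Reactants: 16 alkyne diol
Product: 17 labda-13(16),14-diene-8α,19-diol
Conditions: ethylene (1 atm), second-generation Grubbs catalyst (H2IMes)(PCy3)Cl2Ru=CHPh (5 mol%), CH2Cl2, 40 °C
Reagents that add atoms: ethylene, C=C
Why: Ethylene–alkyne cross-enyne metathesis turns a terminal alkyne into a 2-substituted buta-1,3-diene, and the substrate has no other C=C bond while free hydroxyls are tolerated.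

**Step 14**
Reactants: 17 diene diol
Product: 18 8α-hydroxylabda-13(16),14-dien-19-yl (Z)-3-iodoprop-2-enoate
Conditions: (Z)-3-iodoacrylic acid, DCC, DMAP (10 mol%), CH2Cl2, 0 °C, dark
Reagents that add atoms: (Z)-3-iodoacrylic acid, OC(=O)/C=C\I
Why: Steglich esterification acylates only the primary C19 hydroxyl, the tertiary C8 hydroxyl being unreactive, and low temperature with little DMAP should keep the Z-iodoalkene geometry.

**Step 15**
Reactants: 18 Z-iodoacrylate
Product: 19 8α-hydroxylabda-13(16),14-dien-19-yl (Z)-3-(4-hydroxyphenyl)prop-2-enoate, (4S,5R,8R,9R,10S), the target CNP0197278.1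
Conditions: 4-hydroxyphenylboronic acid, Pd(PPh3)4 (5 mol%), K3PO4, THF–H2O, 23 °C, dark
Reagents that add atoms: 4-hydroxyphenylboronic acid, OB(O)c1ccc(O)cc1
Why: Suzuki–Miyaura coupling of the vinyl iodide at zerovalent palladium is stereoretentive, so the Z geometry is carried into the cinnamate, and free phenol, tertiary alcohol and diene are tolerated at room temperature.

**Compound list**
1 | 5-chloropentanal | O=CCCCCCl | starting material
2 | (R)-5-chloro-2-(hydroxymethyl)pentanal | O=C[C@@H](CO)CCCCl | intermediate
3 | methyl (2Z,4S)-7-chloro-4-(hydroxymethyl)hept-2-enoate (not isolated) | COC(=O)/C=C\[C@@H](CO)CCCCl | intermediate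
4 | (S)-5-(3-chloropropyl)-5,6-dihydro-2H-pyran-2-one | O=C1C=C[C@H](CCCCl)CO1 | intermediate
5 | pent-4-ynal | C#CCCC=O | starting material
6 | (E)-2-methylhept-2-en-6-ynal | O=C/C(C)=C/CCC#C | intermediate
7 | (E)-3-methylocta-1,3-dien-7-yne | C=C/C(C)=C/CCC#C | intermediate
8 | (4S,4aS,8R,8aR)-8-(but-3-yn-1-yl)-4-(3-chloropropyl)-7-methyl-3,4,4a,5,8,8a-hexahydro-1H-isochromen-1-one | C#CCC[C@@H]1[C@@H]2C(=O)OC[C@@H](CCCCl)[C@@H]2CC=C1C | intermediate
9 | 15,16,18-trinorlabd-7-en-13-yne-20,19-olide (4α-H) | C#CCC[C@@H]1[C@@]2(C(=O)OC3)CCC[C@H]3[C@@H]2CC=C1C | intermediate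
10 | 19,20-epoxy-15,16,18-trinorlabd-7-en-13-yn-20-ol (lactol, anomer mixture) | C#CCC[C@@H]1[C@@]2(C(O)OC3)CCC[C@H]3[C@@H]2CC=C1C | intermediate
11 | 19-hydroxy-15,16,18-trinorlabd-7-en-13-yn-20-al N-tosylhydrazone (not isolated) | C#CCC[C@@H]1[C@@]2(C=NNS(=O)(=O)c3ccc(C)cc3)CCC[C@H](CO)[C@@H]2CC=C1C | intermediate
12 | 15,16,18-trinorlabd-7-en-13-yn-19-ol (4α-H) | C#CCC[C@@H]1[C@@]2(C)CCC[C@H](CO)[C@@H]2CC=C1C | intermediate
13 | 7α,8α-epoxy-15,16,18-trinorlabd-13-yn-19-ol | C#CCC[C@@H]1[C@@]2(C)CCC[C@H](CO)[C@@H]2C[C@@H]3[C@@]1(C)O3 | intermediate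
14 | 7α,8α-epoxy-15,16,18-trinorlabd-13-yn-19-al | C#CCC[C@@H]1[C@@]2(C)CCC[C@H](C=O)[C@@H]2C[C@@H]3[C@@]1(C)O3 | intermediate
15 | 7α,8α-epoxy-15,16-dinorlabd-13-yn-19-al | C#CCC[C@@H]1[C@@]2(C)CCC[C@](C)(C=O)[C@@H]2C[C@@H]3[C@@]1(C)O3 | intermediate
16 | 15,16-dinorlabd-13-yne-8α,19-diol | C#CCC[C@@H]1[C@@]2(C)CCC[C@](C)(CO)[C@@H]2CC[C@@]1(C)O | intermediate
17 | labda-13(16),14-diene-8α,19-diol | C=CC(=C)CC[C@@H]1[C@@]2(C)CCC[C@](C)(CO)[C@@H]2CC[C@@]1(C)O | intermediate
18 | 8α-hydroxylabda-13(16),14-dien-19-yl (Z)-3-iodoprop-2-enoate | C=CC(=C)CC[C@@H]1[C@@]2(C)CCC[C@](C)(COC(=O)/C=C\I)[C@@H]2CC[C@@]1(C)O | intermediate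
19 | 8α-hydroxylabda-13(16),14-dien-19-yl (Z)-3-(4-hydroxyphenyl)prop-2-enoate | C=CC(=C)CC[C@@H]1[C@@]2(C)CCC[C@](C)(COC(=O)/C=C\c3ccc(O)cc3)[C@@H]2CC[C@@]1(C)O | target

Total step count: 15. Longest linear sequence: 13 steps (steps 1, 2 and 5–15; the branch through steps 3 and 4 is equally long).

**Steps most likely to fail**

Step 5. The δ-lactone may be too weak a dienophile, so that Lewis acid-induced oligomerisation of the diene outruns the cycloaddition, or the 2-methyl group of the diene may erode the regiocontrol. The fallback activates the dienophile instead of forcing the conditions. It sets out from 4: addition of Br2 (CH2Cl2, 0 °C) should give the trans-dibromide of 4, 3,4-dibromo-5-(3-chloropropyl)oxan-2-one F1. Et3N then eliminates HBr to the α-bromo lactone (S)-3-bromo-5-(3-chloropropyl)-5,6-dihydro-2H-pyran-2-one F2, a more electron-poor and more strongly polarised dienophile of the same shape. Its Diels–Alder reaction with 7 under mild Lewis acid promotion should follow the same facial and endo preferences and give the 8a-bromo derivative of 8 F3. Zn dust in AcOH removes the bromine through the zinc enolate and the route is rejoined at 8; either C10 epimer is acceptable because step 6 passes through the enolate.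

Step 11. The hindered aldehyde enolate may undergo O-methylation or aldol self-condensation, or the two faces of the enolate may not be discriminated well enough. The fallback sets out from 14 and moves the alkylation to an ester enolate. Pinnick oxidation (NaClO2, NaH2PO4, 2-methylbut-2-ene) should give 7α,8α-epoxy-15,16,18-trinorlabd-13-yn-19-oic acid F4, and Me3SiCHN2 its methyl ester F5. Deprotonation with LiN(i-Pr)2 and alkylation with MeI from the equatorial face should give methyl 7α,8α-epoxy-15,16-dinorlabd-13-yn-19-oate F6. LiAlH4 in THF then reduces the ester and opens the epoxide at C7, and the route is rejoined at 16.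

Step 2. Under the basic olefination conditions the unprotected β-hydroxy aldehyde may lose formaldehyde by retro-aldol cleavage, eliminate water, or epimerise at C4, and Z selectivity may be incomplete. The fallback sets out from 2 and avoids base: Wittig olefination with Ph3P=CHCO2Me in CH2Cl2 at 23 °C should give methyl (2E,4S)-7-chloro-4-(hydroxymethyl)hept-2-enoate F7. Irradiation at 300 nm in MeCN equilibrates the E and Z isomers, and the Z isomer lactonises irreversibly, so the route is rejoined at 4.

**Further compounds**
F1 | step 5 | 3,4-dibromo-5-(3-chloropropyl)oxan-2-one (trans-dibromide of 4, C5 of the ring as in 4) | O=C1C(Br)C(Br)[C@H](CCCCl)CO1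
F2 | step 5 | (S)-3-bromo-5-(3-chloropropyl)-5,6-dihydro-2H-pyran-2-one | O=C1C(Br)=C[C@H](CCCCl)CO1
F3 | step 5 | 8a-bromo derivative of 8 (bromine in place of the C10 hydrogen) | C#CCC[C@@H]1[C@]2(Br)C(=O)OC[C@@H](CCCCl)[C@@H]2CC=C1C
F4 | step 11 | 7α,8α-epoxy-15,16,18-trinorlabd-13-yn-19-oic acid | C#CCC[C@@H]1[C@@]2(C)CCC[C@H](C(=O)O)[C@@H]2C[C@@H]3[C@@]1(C)O3
F5 | step 11 | methyl 7α,8α-epoxy-15,16,18-trinorlabd-13-yn-19-oate | C#CCC[C@@H]1[C@@]2(C)CCC[C@H](C(=O)OC)[C@@H]2C[C@@H]3[C@@]1(C)O3
F6 | step 11 | methyl 7α,8α-epoxy-15,16-dinorlabd-13-yn-19-oate | C#CCC[C@@H]1[C@@]2(C)CCC[C@](C)(C(=O)OC)[C@@H]2C[C@@H]3[C@@]1(C)O3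
F7 | step 2 | methyl (2E,4S)-7-chloro-4-(hydroxymethyl)hept-2-enoate | COC(=O)/C=C/[C@@H](CO)CCCCl
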